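**Retrosynthetic overview**
- The target's free guaiacyl phenol is carried as an isopropyl ether and unmasked last with BCl3, leaving the three methyl ethers in place.
- Ring C (chromone numbering O1, C2, C3, C4, C4a, C5 to C8, C8a) is cut at C4–C4a by intramolecular Friedel–Crafts acylation of a 3-aryloxypent-2-enoic acid. The strategy rests on aryl carbon C4a of ring A, which is ortho to O1 and para to the C7 methoxy group and so the most electron-rich free carbon of the 3,4-dimethoxyphenyl ether.
- The enol ether bond C2–O1 comes from oxa-Michael addition of 3,4-dimethoxyphenol to methyl 5-(4-isopropoxy-3-methoxyphenyl)pent-2-ynoate.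
- The ynoate comes from a β-keto ester (enol triflation and elimination), itself made by γ-alkylation of the methyl acetoacetate dianion with the benzylic bromide from 4-isopropoxy-3-methoxybenzaldehyde.
- Ring order: ring A and the guaiacyl ring are bought; ring C is the only ring formed, in step 7.

Key step: step 7

Assumption: the carbonate-mediated phenoxide addition of step 5 is taken to settle at the more stable E enol ether (aryloxy group trans to the ester). The acid is therefore isolated as the E isomer, and the Z acid that actually cyclises is expected to form from it in the acidic medium of step 7.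

**Step 1**
Reactants: 1 4-isopropoxy-3-methoxybenzaldehyde
Product: 2 (4-isopropoxy-3-methoxyphenyl)methanol
Conditions: NaBH4, MeOH, 0 °C to rt
Reagents that add atoms: none
Why: Borohydride reduction of an aromatic aldehyde to the benzylic alcohol is fast and leaves the aryl ethers untouched.

**Step 2**
Reactants: 2 (4-isopropoxy-3-methoxyphenyl)methanol
Product: 3 4-(bromomethyl)-2-methoxy-1-(propan-2-yloxy)benzene
Conditions: PBr3 (0.4 equiv), CH2Cl2, 0 °C; cold aq. NaHCO3 wash, used at once
Reagents that add atoms: phosphorus tribromide, BrP(Br)Br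
Why: Bromination of a primary benzylic alcohol with PBr3 (phosphite ester formation, then bromide displacement) is standard, and the labile electron-rich bromide is carried on without storage.

**Step 3**
Reactants: 3 4-(bromomethyl)-2-methoxy-1-(propan-2-yloxy)benzene; 4 methyl acetoacetate
Product: 6 methyl 5-(4-isopropoxy-3-methoxyphenyl)-3-oxopentanoate, via methyl acetoacetate dianion 5 (not isolated)
Conditions: 4 (1.3 equiv), NaH, THF, 0 °C; n-BuLi, 0 °C; then 3, 0 °C to rt; 1 M HCl work-up
Reagents that add atoms: none
Why: Weiler dianion alkylation, in which the terminal γ-carbon of the acetoacetate dianion is the most nucleophilic site and displaces the benzylic bromide by SN2.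

**Step 4**
Reactants: 6 methyl 5-(4-isopropoxy-3-methoxyphenyl)-3-oxopentanoate
Product: 8 methyl 5-(4-isopropoxy-3-methoxyphenyl)pent-2-ynoate, via Z enol triflate 7 (not isolated)
Conditions: LiN(SiMe3)2 (1.1 equiv), THF, −78 °C; Tf2O (1.1 equiv); then LiN(SiMe3)2 (2.2 equiv), −78 °C to 0 °C
Reagents that add atoms: none
Why: O-Triflation of the chelated lithium enolate should give the Z enol triflate, from which the second charge of base expels triflate by anionic elimination, a known one-pot passage from β-keto esters without an α-substituent to conjugated 2-alkynoates.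

**Step 5**
Reactants: 8 methyl 5-(4-isopropoxy-3-methoxyphenyl)pent-2-ynoate; 9 3,4-dimethoxyphenol
Product: 10 methyl (2E)-3-(3,4-dimethoxyphenoxy)-5-(4-isopropoxy-3-methoxyphenyl)pent-2-enoate
Conditions: 9 (1.2 equiv), K2CO3 (0.5 equiv), DMF, 70 °C, under N2
Reagents that add atoms: none
Why: Base-mediated oxa-Michael addition (hydroaryloxylation) of the phenoxide to C3 of the ynoate, where reversible addition under carbonate should let the enol ether settle as the more stable E isomer.

**Step 6**
Reactants: 10 methyl (2E)-3-(3,4-dimethoxyphenoxy)-5-(4-isopropoxy-3-methoxyphenyl)pent-2-enoate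
Product: 11 (2E)-3-(3,4-dimethoxyphenoxy)-5-(4-isopropoxy-3-methoxyphenyl)pent-2-enoic acid
Conditions: LiOH·H2O, THF/MeOH/H2O, rt to 40 °C; then 1 M HCl to pH 3, 0 °C
Reagents that add atoms: lithium hydroxide (supplies the carboxyl oxygen), [Li+].[OH-]
Why: Saponification of the methyl ester by acyl–oxygen cleavage, in which the electron-rich aryloxide is too poor a leaving group for conjugate displacement at C3 to compete and cold dilute acid on work-up spares the enol ether.

**Step 7**
Reactants: 11 (2E)-3-(3,4-dimethoxyphenoxy)-5-(4-isopropoxy-3-methoxyphenyl)pent-2-enoic acid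
Product: 14 2-[2-(4-isopropoxy-3-methoxyphenyl)ethyl]-6,7-dimethoxy-4H-chromen-4-one, via Z acid 12 (not isolated), via acylium ion 13 (not isolated)
Conditions: P2O5/MeSO3H (1:10 w/w, Eaton's reagent), CH2Cl2, 0 °C to rt; then ice, aq. NaHCO3
Reagents that add atoms: none
Why: In P2O5/MeSO3H the E acid 11 equilibrates with the Z acid 12 by reversible protonation at C2, which gives an aryloxy-stabilised carbocation that rotates freely about C2–C3, and the activated carboxyl group of 12 ionises to acylium ion 13, whose carbon is attacked by aryl carbon C4a before loss of the C4a proton restores aromatic ring A. The closest known reaction is the acid-mediated cyclisation of 3-aryloxyacrylic and 3-aryloxycrotonic acids to chromones, an intramolecular Friedel–Crafts acylation. Ring C closes as a six-membered ring through the C4–C4a bond, the arene attacking the exocyclic acylium carbon (formally 6-exo-dig). No stereocentre is created, and the double-bond geometry is lost in the ring. The step needs acylation of ring A at the carbon ortho to O1 and para to the C7 methoxy group, which is favoured over the hindered carbon between the two oxygens, and it needs the equally electron-rich guaiacyl ring to stay out, which ring size secures because from 12 that ring cannot reach the acylium carbon and from the E form it could close only a seven-membered ring. The trioxygenated ring A should react at 0 °C to room temperature, mild enough for the isopropyl ether to survive.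

**Step 8**
Reactants: 14 2-[2-(4-isopropoxy-3-methoxyphenyl)ethyl]-6,7-dimethoxy-4H-chromen-4-one
Product: 15 2-[2-(4-hydroxy-3-methoxyphenyl)ethyl]-6,7-dimethoxy-4H-chromen-4-one
Conditions: BCl3 (1 M in CH2Cl2, 3 equiv), CH2Cl2, −78 °C to 0 °C; then H2O
Reagents that add atoms: none
Why: Lewis-acid ether cleavage, in which the boron-complexed secondary isopropyl ether is dealkylated by chloride far faster than a methyl ether and no methoxy group sits peri to the chromone carbonyl where chelation would assist demethylation.

**Compound list**
1 | 4-isopropoxy-3-methoxybenzaldehyde | COc1cc(C=O)ccc1OC(C)C | starting material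
2 | (4-isopropoxy-3-methoxyphenyl)methanol | COc1cc(CO)ccc1OC(C)C | intermediate
3 | 4-(bromomethyl)-2-methoxy-1-(propan-2-yloxy)benzene | COc1cc(CBr)ccc1OC(C)C | intermediate
4 | methyl acetoacetate | COC(=O)CC(C)=O | starting material
5 | methyl acetoacetate dianion (sodium lithium 1-methoxybuta-1,3-diene-1,3-diolate) | [Na+].[Li+].COC([O-])=CC([O-])=C | intermediate (not isolated)
6 | methyl 5-(4-isopropoxy-3-methoxyphenyl)-3-oxopentanoate | COC(=O)CC(=O)CCc1ccc(OC(C)C)c(OC)c1 | intermediate
7 | methyl (2Z)-5-(4-isopropoxy-3-methoxyphenyl)-3-(trifluoromethanesulfonyloxy)pent-2-enoate | COC(=O)/C=C(\OS(=O)(=O)C(F)(F)F)CCc1ccc(OC(C)C)c(OC)c1 | intermediate (not isolated)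
8 | methyl 5-(4-isopropoxy-3-methoxyphenyl)pent-2-ynoate | COC(=O)C#CCCc1ccc(OC(C)C)c(OC)c1 | intermediate
9 | 3,4-dimethoxyphenol | COc1ccc(O)cc1OC | starting material
10 | methyl (2E)-3-(3,4-dimethoxyphenoxy)-5-(4-isopropoxy-3-methoxyphenyl)pent-2-enoate | COC(=O)/C=C(/Oc1ccc(OC)c(OC)c1)CCc1ccc(OC(C)C)c(OC)c1 | intermediate
11 | (2E)-3-(3,4-dimethoxyphenoxy)-5-(4-isopropoxy-3-methoxyphenyl)pent-2-enoic acid | OC(=O)/C=C(/Oc1ccc(OC)c(OC)c1)CCc1ccc(OC(C)C)c(OC)c1 | intermediate
12 | (2Z)-3-(3,4-dimethoxyphenoxy)-5-(4-isopropoxy-3-methoxyphenyl)pent-2-enoic acid | OC(=O)/C=C(\Oc1ccc(OC)c(OC)c1)CCc1ccc(OC(C)C)c(OC)c1 | intermediate (not isolated)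
13 | (2Z)-3-(3,4-dimethoxyphenoxy)-5-(4-isopropoxy-3-methoxyphenyl)pent-2-enoylium methanesulfonate (acylium ion) | CS(=O)(=O)[O-].O=[C+]/C=C(\Oc1ccc(OC)c(OC)c1)CCc1ccc(OC(C)C)c(OC)c1 | intermediate (not isolated)
14 | 2-[2-(4-isopropoxy-3-methoxyphenyl)ethyl]-6,7-dimethoxy-4H-chromen-4-one | COc1cc(CCc2cc(=O)c3cc(OC)c(OC)cc3o2)ccc1OC(C)C | intermediate
15 | 2-[2-(4-hydroxy-3-methoxyphenyl)ethyl]-6,7-dimethoxy-4H-chromen-4-one | COc1cc(CCc2cc(=O)c3cc(OC)c(OC)cc3o2)ccc1O | target

**Step count**
Total steps: 8. Longest linear sequence: 8 steps (1 to 15).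

**Steps most likely to fail**

Step 7. The cationic intermediates may be diverted before ring C closes. If E/Z equilibration is slow, the guaiacyl ring may capture the electrophilic C3 or the E-configured acylium carbon (five- or seven-membered closure). The acid may also strip the isopropyl group, and the cation released would alkylate an electron-rich ring. The fallback builds ring C by Claisen condensation and cyclodehydration instead, setting out from 1 and coming back at 14. Wittig olefination of 1 with methyl (triphenylphosphoranylidene)acetate (toluene, 80 °C) should give methyl (2E)-3-(4-isopropoxy-3-methoxyphenyl)prop-2-enoate F1. Hydrogenation (H2, Pd/C, EtOAc) should give methyl 3-(4-isopropoxy-3-methoxyphenyl)propanoate F2. Claisen condensation of F2 with commercially available 1-(2-hydroxy-4,5-dimethoxyphenyl)ethanone (NaH, THF, reflux) should give 1-(2-hydroxy-4,5-dimethoxyphenyl)-5-(4-isopropoxy-3-methoxyphenyl)pentane-1,3-dione F3. Acid-catalysed cyclodehydration of F3 (catalytic HCl, MeOH, 50 °C) closes the pyranone at O1–C2 and returns to 14.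

Step 4. The anionic elimination may stop at the enol triflate, or excess base may drive prototropic drift of the ynoate to allenic and dienoic isomers. The fallback reaches the ynoate by acetylide chemistry without the β-keto ester, setting out from 3 and coming back at 8. Alkylation of 3-lithio-1-(trimethylsilyl)propyne (from 1-(trimethylsilyl)propyne and n-BuLi, THF, −78 °C) with 3 should give [4-(4-isopropoxy-3-methoxyphenyl)but-1-yn-1-yl]trimethylsilane F4. Desilylation (K2CO3, MeOH, rt) should give 4-(but-3-yn-1-yl)-2-methoxy-1-(propan-2-yloxy)benzene F5. Deprotonation of F5 (n-BuLi, THF, −78 °C) and trapping with methyl chloroformate returns to 8.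

Step 5. Propargyl–allenyl prototropy of the ynoate under carbonate may outrun phenoxide addition, or addition to the β-alkyl ynoate may stall. The fallback replaces direct addition by addition–elimination on a better acceptor, setting out from 8 and coming back at 10. Hydroiodination of 8 by anti addition (NaI, AcOH, 70 °C) should give methyl (2Z)-3-iodo-5-(4-isopropoxy-3-methoxyphenyl)pent-2-enoate F6. Vinylic substitution of F6 by the phenoxide of 9 (K2CO3, DMF, 40 °C, then 70 °C to let the enol ether geometry equilibrate) should return to the E ester 10.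

**Further compounds**
F1 | step 7 | methyl (2E)-3-(4-isopropoxy-3-methoxyphenyl)prop-2-enoate | COC(=O)/C=C/c1ccc(OC(C)C)c(OC)c1
F2 | step 7 | methyl 3-(4-isopropoxy-3-methoxyphenyl)propanoate | COC(=O)CCc1ccc(OC(C)C)c(OC)c1
F3 | step 7 | 1-(2-hydroxy-4,5-dimethoxyphenyl)-5-(4-isopropoxy-3-methoxyphenyl)pentane-1,3-dione | COc1cc(O)c(cc1OC)C(=O)CC(=O)CCc1ccc(OC(C)C)c(OC)c1
F4 | step 4 | [4-(4-isopropoxy-3-methoxyphenyl)but-1-yn-1-yl]trimethylsilane | C[Si](C)(C)C#CCCc1ccc(OC(C)C)c(OC)c1
F5 | step 4 | 4-(but-3-yn-1-yl)-2-methoxy-1-(propan-2-yloxy)benzene | C#CCCc1ccc(OC(C)C)c(OC)c1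
F6 | step 5 | methyl (2Z)-3-iodo-5-(4-isopropoxy-3-methoxyphenyl)pent-2-enoate | COC(=O)/C=C(\I)CCc1ccc(OC(C)C)c(OC)c1
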